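The route rests on disconnecting the lower C8a–O1 bond while lower ring A is dearomatised. The feature exploited is that C8a, the ring A carbon carrying O1, sits meta to the C7 hydroxyl and next to C4a, and that the lower pyran has a cis C2-aryl/C3-oxygen pair. The precursor is a para-quinol dienone (C7 carbonyl, C4a carbinol, C5 benzyloxy) that carries the benzylated upper flavan on C8 and a (1R,2R) syn-diol monobenzyl ether chain on C4a. In one operation its benzylic hydroxyl adds to C8a, closing the pyran with retention at C2, and loss of the C4a hydroxyl re-forms ring A as the C7 phenol.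

Key step: step 13

Remarks and assumptions on the chemistry:
- Lower-unit positions are given in flavan numbering (C2, C3, C4, C4a, C5–C8, C8a) throughout, also for open-chain and dearomatised compounds.
- The two resorcinol oxygens must be differentiated from the start. The oxygen ortho to the chain (later C5–O) is benzylated. The para oxygen (later C7–O) is silylated only for the organometallic step and is free from step 8 on, so that it can direct the union and later be oxidised.
- The C3 unit is introduced as methyl (R)-glycidate. The aldehyde then comes from an ester reduction, and no alcohol oxidation is needed next to a free phenol.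
- A 4-alkylresorcinol has two activated ring carbons. The one between the oxygens is the more hindered, so the union is expected at the carbon ortho to the free hydroxyl and para to the benzyloxy group (later C8).
- Quinol 19 forms as both C4a epimers and is used as the mixture, so its SMILES leaves C4a open. Adduct 20 has three transient centres (C4a, C8, C8a; ring fusion cis) that are left open and vanish on aromatisation.
- The upper C4 centre has one spatial arrangement (2,4-trans) from 14 onwards. Its CIP label is S in 14, 15, 18 and 20 and R in 19, 21 and 22 only because the priority of the lower ring changes.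
- Assumption for step 2: the (S)-configured biaryl bisphosphine is taken to give the 2S flavanone, by analogy with rhodium-catalysed aryl transfer to cyclic enones. The sense should be confirmed on 4 and the antipodal ligand used if it is opposite.

Step 1
Reactants: 1 7-hydroxychromone
Product: 2 7-(benzyloxy)chromone
Conditions: BnBr, K2CO3, DMF, 25 °C
Reagents that add atoms: benzyl bromide, BrCc1ccccc1
Why: Williamson etherification of the acidic 7-hydroxyl should proceed cleanly, since the chromone ring is stable to carbonate in an aprotic solvent.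

Step 2
Reactants: 2 7-(benzyloxy)chromone; 3 [3,4-bis(benzyloxy)phenyl]boronic acid
Product: 4 (2S)-7-(benzyloxy)-2-[3,4-bis(benzyloxy)phenyl]chroman-4-one
Conditions: [Rh(OH)(C8H12)]2 (1,5-cyclooctadiene complex, cat.), (S)-MeO-F12-BIPHEP, CH2Cl2/H2O, 20 °C
Reagents that add atoms: none
Why: Rhodium-catalysed asymmetric 1,4-addition of the arylboronic acid to the chromone (Hayashi–Miyaura reaction) should give the flavanone; the chiral bisphosphine on monovalent rhodium selects the enone face and so sets C2 as S, and the base-free medium avoids racemisation by ring opening.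

Step 3
Reactants: 4 (2S)-7-(benzyloxy)-2-[3,4-bis(benzyloxy)phenyl]chroman-4-one
Product: 5 (2S,4S)-7-(benzyloxy)-2-[3,4-bis(benzyloxy)phenyl]chroman-4-ol (2,4-cis)
Conditions: NaBH4, THF/MeOH, 0 °C
Reagents that add atoms: none
Why: Borohydride reduction of the aryl ketone should give mainly the 2,4-cis alcohol without touching C2; the C4 configuration does not matter because C4 is ionised in step 9.

Step 4
Reactants: 6 4-bromoresorcinol
Product: 7 2-bromo-5-(triisopropylsilyloxy)phenol
Conditions: i-Pr3SiCl (1.0 equiv), imidazole, CH2Cl2, 0 °C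
Reagents that add atoms: chlorotriisopropylsilane, CC(C)[Si](Cl)(C(C)C)C(C)C
Why: Silylation under steric control should take the hydroxyl para to bromine, because the bulky chlorosilane is kept away from the hydroxyl flanked by bromine.

Step 5
Reactants: 7 2-bromo-5-(triisopropylsilyloxy)phenol
Product: 8 [3-(benzyloxy)-4-bromophenoxy]triisopropylsilane
Conditions: BnBr, K2CO3, acetone, 55 °C
Reagents that add atoms: benzyl bromide, BrCc1ccccc1
Why: Williamson etherification of the remaining, more acidic ortho-bromophenol should occur, and the hindered aryl triisopropylsilyl ether should survive anhydrous carbonate.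

Step 6
Reactants: 8 [3-(benzyloxy)-4-bromophenoxy]triisopropylsilane; 9 methyl (2R)-oxirane-2-carboxylate (methyl (R)-glycidate)
Product: 11 methyl (2R)-3-[2-(benzyloxy)-4-(triisopropylsilyloxy)phenyl]-2-hydroxypropanoate, via arylmagnesium bromide 10 (not isolated)
Conditions: Mg, LiCl, THF, 25 °C; then 9, CuBr·SMe2 (10 mol%), THF, −40 to −20 °C
Reagents that add atoms: none
Why: Magnesium insertion gives the aryl Grignard reagent (the silyloxy group is para and cannot migrate to carbon), and copper-catalysed SN2 opening of the glycidic ester at its terminal CH2 should spare the ester at low temperature and leave the stereocentre untouched, so R is carried over.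

Step 7
Reactants: 11 methyl (2R)-3-[2-(benzyloxy)-4-(triisopropylsilyloxy)phenyl]-2-hydroxypropanoate
Product: 12 methyl (2R)-2-(benzyloxy)-3-[2-(benzyloxy)-4-(triisopropylsilyloxy)phenyl]propanoate
Conditions: BnBr, Ag2O, CH2Cl2, 25 °C, dark
Reagents that add atoms: benzyl bromide, BrCc1ccccc1
Why: Silver-oxide-mediated O-benzylation (Purdie alkylation) of the alpha-hydroxy ester runs without strong base, so neither epimerisation at the alpha carbon nor silyl transfer is expected.

Step 8
Reactants: 12 methyl (2R)-2-(benzyloxy)-3-[2-(benzyloxy)-4-(triisopropylsilyloxy)phenyl]propanoate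
Product: 13 methyl (2R)-2-(benzyloxy)-3-[2-(benzyloxy)-4-hydroxyphenyl]propanoate
Conditions: Bu4NF, AcOH, THF, 0 °C
Reagents that add atoms: none
Why: Fluoride cleaves the aryl silyl ether rapidly, and the acetic acid buffer should protect the alpha-benzyloxy ester from base-induced epimerisation.

Step 9
Reactants: 13 methyl (2R)-2-(benzyloxy)-3-[2-(benzyloxy)-4-hydroxyphenyl]propanoate; 5 (2S,4S)-7-(benzyloxy)-2-[3,4-bis(benzyloxy)phenyl]chroman-4-ol
Product: 14 methyl (2R)-2-(benzyloxy)-3-{2-(benzyloxy)-4-hydroxy-5-[(2S,4S)-7-(benzyloxy)-2-(3,4-bis(benzyloxy)phenyl)chroman-4-yl]phenyl}propanoate (upper flavan 2,4-trans)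
Conditions: 13 (2 equiv, excess recovered), BF3·OEt2 (0.5 equiv), CH2Cl2, −40 to −20 °C, slow addition of 5
Reagents that add atoms: none
Why: Friedel–Crafts alkylation: 5 ionises to a flavan-4-yl cation stabilised by O1 and the 7-benzyloxy group, the phenol attacks through the ring carbon ortho to its hydroxyl and para to its benzyloxy group (later C8), and axial attack on the half-chair cation should place the new aryl group trans to the equatorial C2 aryl group, which sets the upper C4 centre.

Step 10
Reactants: 14 methyl (2R)-2-(benzyloxy)-3-{2-(benzyloxy)-4-hydroxy-5-[(2S,4S)-7-(benzyloxy)-2-(3,4-bis(benzyloxy)phenyl)chroman-4-yl]phenyl}propanoate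
Product: 15 (2R)-2-(benzyloxy)-3-{2-(benzyloxy)-4-hydroxy-5-[(2S,4S)-7-(benzyloxy)-2-(3,4-bis(benzyloxy)phenyl)chroman-4-yl]phenyl}propanal
Conditions: i-Bu2AlH (2.3 equiv), CH2Cl2, −78 °C; crude aldehyde used at once
Reagents that add atoms: none
Why: Partial reduction of an alpha-alkoxy ester should stop at the aldehyde stage, because the chelated tetrahedral aluminate is stable at −78 °C and collapses only on work-up; the phenol is masked in the flask as its aluminium phenoxide and the alpha centre is not exposed to base.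

Step 11
Reactants: 15 (2R)-2-(benzyloxy)-3-{2-(benzyloxy)-4-hydroxy-5-[(2S,4S)-7-(benzyloxy)-2-(3,4-bis(benzyloxy)phenyl)chroman-4-yl]phenyl}propanal; 16 5-bromo-1,2,3-tris(benzyloxy)benzene
Product: 18 (1R,2R)-2-(benzyloxy)-3-{2-(benzyloxy)-4-hydroxy-5-[(2S,4S)-7-(benzyloxy)-2-(3,4-bis(benzyloxy)phenyl)chroman-4-yl]phenyl}-1-[3,4,5-tris(benzyloxy)phenyl]propan-1-ol (syn), via arylmagnesium bromide 17 (not isolated)
Conditions: 16, Mg, THF, 40 °C; then 15, MgBr2·OEt2, CH2Cl2, −78 °C, 17 (3.5 equiv)
Reagents that add atoms: none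
Why: Chelation-controlled Grignard addition (Cram chelate model): magnesium bridges the aldehyde and alpha-benzyloxy oxygens and the aryl group adds to the face opposite the CH2Ar substituent, which should set the carbinol centre as R and give the syn diol monoether; one equivalent of 17 is spent on the phenol.

Step 12
Reactants: 18 (1R,2R)-2-(benzyloxy)-3-{2-(benzyloxy)-4-hydroxy-5-[(2S,4S)-7-(benzyloxy)-2-(3,4-bis(benzyloxy)phenyl)chroman-4-yl]phenyl}-1-[3,4,5-tris(benzyloxy)phenyl]propan-1-ol
Product: 19 para-quinol dienone: lower ring A as cyclohexa-2,5-dienone with C7 carbonyl, C8 carrying the upper (2S,4R)-7-(benzyloxy)-2-[3,4-bis(benzyloxy)phenyl]chroman-4-yl group, C8a–H, C5 benzyloxy, and C4a carbinol (both epimers) bearing the (2R,3R)-2-(benzyloxy)-3-hydroxy-3-[3,4,5-tris(benzyloxy)phenyl]propyl chain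
Conditions: PhI(OAc)2 (1.1 equiv), MeCN/THF/H2O, 0 °C
Reagents that add atoms: water, O
Why: Oxidative dearomatisation of a para-alkylphenol by trivalent iodine: water should capture the phenoxenium intermediate at the alkyl-bearing para carbon C4a, while benzyl ethers and the secondary alcohol are inert to the reagent.

Step 13
Reactants: 19 para-quinol dienone (both C4a epimers)
Product: 21 octa-O-benzyl (2S,4R)-flavan-(4→8)-epigallocatechin with free lower C7 hydroxyl, via oxa-Michael adduct 20 (not isolated)
Conditions: DBU (0.3 equiv), THF, 0 to 20 °C; then camphorsulfonic acid (1.0 equiv), 20 to 40 °C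
Reagents that add atoms: none
Why: Base generates the benzylic alkoxide, which adds reversibly to C8a, the unsubstituted beta-carbon of the cross-conjugated dienone; the closest known reaction type is the intramolecular oxa-Michael cyclisation of hydroxyalkyl para-quinols followed by acid-promoted dehydrative aromatisation to meta-oxygenated phenols. The pyran closes in a 6-exo-trig mode and is necessarily cis-fused, so both C4a epimers can cyclise. After acidification the adduct enolises towards C8 to an arene hydrate, which loses the C4a hydroxyl and the C8a proton irreversibly and gives ring A with O1 meta to the C7 phenol. No stereocentre is created: C4a, C8 and C8a end as sp2 carbons, and C2 keeps its R configuration because its C–O bond is never broken, so the syn diol maps onto the 2,3-cis flavan-3-ol. Regioselectivity is needed between C8a and the benzyloxy-bearing beta-carbon C5; it is secured because C5 is a fully substituted, less electrophilic vinylogous-ester carbon and because the addition is run under base before any acid is present. Chemoselectivity is secured because the C3 oxygen is benzylated and the tertiary C4a hydroxyl cannot reach either beta-carbon.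

Step 14
Reactants: 21 octa-O-benzyl (2S,4R)-flavan-(4→8)-epigallocatechin with free lower C7 hydroxyl
Product: 22 (2S,4R)-7,3',4'-trihydroxyflavan-(4→8)-(2R,3R)-epigallocatechin (target)
Conditions: H2 (1 atm), Pd(OH)2/C, THF/MeOH, 25 °C
Reagents that add atoms: none
Why: Hydrogenolysis should remove all eight benzyl ethers, while the cyclic benzylic C2–O1 bonds and the diarylmethine C4–C8 bond are expected to survive these mild conditions.

Compound list
1 | 7-hydroxychromone | O=c1ccoc2cc(O)ccc12 | starting material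
2 | 7-(benzyloxy)chromone | O=c1ccoc2cc(OCc3ccccc3)ccc12 | intermediate
3 | [3,4-bis(benzyloxy)phenyl]boronic acid | OB(O)c1ccc(OCc2ccccc2)c(OCc2ccccc2)c1 | starting material
4 | (2S)-7-(benzyloxy)-2-[3,4-bis(benzyloxy)phenyl]chroman-4-one | O=C1C[C@@H](c2ccc(OCc3ccccc3)c(OCc3ccccc3)c2)Oc2cc(OCc3ccccc3)ccc21 | intermediate
5 | (2S,4S)-7-(benzyloxy)-2-[3,4-bis(benzyloxy)phenyl]chroman-4-ol (2,4-cis) | O[C@H]1C[C@@H](c2ccc(OCc3ccccc3)c(OCc3ccccc3)c2)Oc2cc(OCc3ccccc3)ccc21 | intermediate
6 | 4-bromoresorcinol | Oc1ccc(Br)c(O)c1 | starting material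
7 | 2-bromo-5-(triisopropylsilyloxy)phenol | Oc1cc(O[Si](C(C)C)(C(C)C)C(C)C)ccc1Br | intermediate
8 | [3-(benzyloxy)-4-bromophenoxy]triisopropylsilane | CC(C)[Si](Oc1ccc(Br)c(OCc2ccccc2)c1)(C(C)C)C(C)C | intermediate
9 | methyl (2R)-oxirane-2-carboxylate (methyl (R)-glycidate) | COC(=O)[C@H]1CO1 | starting material
10 | [2-(benzyloxy)-4-(triisopropylsilyloxy)phenyl]magnesium bromide | Br[Mg]c1ccc(O[Si](C(C)C)(C(C)C)C(C)C)cc1OCc1ccccc1 | intermediate
11 | methyl (2R)-3-[2-(benzyloxy)-4-(triisopropylsilyloxy)phenyl]-2-hydroxypropanoate | COC(=O)[C@H](O)Cc1ccc(O[Si](C(C)C)(C(C)C)C(C)C)cc1OCc1ccccc1 | intermediate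
12 | methyl (2R)-2-(benzyloxy)-3-[2-(benzyloxy)-4-(triisopropylsilyloxy)phenyl]propanoate | COC(=O)[C@H](OCc1ccccc1)Cc1ccc(O[Si](C(C)C)(C(C)C)C(C)C)cc1OCc1ccccc1 | intermediate
13 | methyl (2R)-2-(benzyloxy)-3-[2-(benzyloxy)-4-hydroxyphenyl]propanoate | COC(=O)[C@H](OCc1ccccc1)Cc1ccc(O)cc1OCc1ccccc1 | intermediate
14 | methyl (2R)-2-(benzyloxy)-3-{2-(benzyloxy)-4-hydroxy-5-[(2S,4S)-7-(benzyloxy)-2-(3,4-bis(benzyloxy)phenyl)chroman-4-yl]phenyl}propanoate (2,4-trans flavan) | c1ccccc1COc1ccc2c(c1)O[C@H](c1ccc(OCc3ccccc3)c(OCc3ccccc3)c1)C[C@H]2c1cc(C[C@@H](OCc2ccccc2)C(=O)OC)c(OCc2ccccc2)cc1O | intermediate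
15 | (2R)-2-(benzyloxy)-3-{2-(benzyloxy)-4-hydroxy-5-[(2S,4S)-7-(benzyloxy)-2-(3,4-bis(benzyloxy)phenyl)chroman-4-yl]phenyl}propanal | c1ccccc1COc1ccc2c(c1)O[C@H](c1ccc(OCc3ccccc3)c(OCc3ccccc3)c1)C[C@H]2c1cc(C[C@@H](OCc2ccccc2)C=O)c(OCc2ccccc2)cc1O | intermediate
16 | 5-bromo-1,2,3-tris(benzyloxy)benzene | Brc1cc(OCc2ccccc2)c(OCc2ccccc2)c(OCc2ccccc2)c1 | starting material
17 | [3,4,5-tris(benzyloxy)phenyl]magnesium bromide | Br[Mg]c1cc(OCc2ccccc2)c(OCc2ccccc2)c(OCc2ccccc2)c1 | intermediate
18 | (1R,2R)-2-(benzyloxy)-3-{2-(benzyloxy)-4-hydroxy-5-[(2S,4S)-7-(benzyloxy)-2-(3,4-bis(benzyloxy)phenyl)chroman-4-yl]phenyl}-1-[3,4,5-tris(benzyloxy)phenyl]propan-1-ol (syn diol monobenzyl ether) | c1ccccc1COc1ccc2c(c1)O[C@H](c1ccc(OCc3ccccc3)c(OCc3ccccc3)c1)C[C@H]2c1cc(C[C@@H](OCc2ccccc2)[C@H](O)c2cc(OCc3ccccc3)c(OCc3ccccc3)c(OCc3ccccc3)c2)c(OCc2ccccc2)cc1O | intermediate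
19 | para-quinol dienone (C7 carbonyl, C8 upper (2S,4R)-flavan-4-yl, C5 benzyloxy, C4a carbinol as both epimers with the (2R,3R) diol monobenzyl ether chain) | c1ccccc1COc1ccc2c(c1)O[C@H](c1ccc(OCc3ccccc3)c(OCc3ccccc3)c1)C[C@H]2C1=CC(O)(C[C@@H](OCc2ccccc2)[C@H](O)c2cc(OCc3ccccc3)c(OCc3ccccc3)c(OCc3ccccc3)c2)C(OCc2ccccc2)=CC1=O | intermediate
20 | oxa-Michael adduct (cis-fused lower pyran (2R,3R) on a 4a-hydroxy-5-benzyloxy cyclohex-5-en-7-one; C4a, C8 and C8a left open) | c1ccccc1COc1ccc2c(c1)O[C@H](c1ccc(OCc3ccccc3)c(OCc3ccccc3)c1)C[C@H]2C1C(=O)C=C(OCc2ccccc2)C2(O)C[C@@H](OCc3ccccc3)[C@@H](c3cc(OCc4ccccc4)c(OCc4ccccc4)c(OCc4ccccc4)c3)OC12 | intermediate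
21 | octa-O-benzyl (2S,4R)-7,3',4'-trihydroxyflavan-(4→8)-(2R,3R)-epigallocatechin with free lower C7 hydroxyl | c1ccccc1COc1ccc2c(c1)O[C@H](c1ccc(OCc3ccccc3)c(OCc3ccccc3)c1)C[C@H]2c1c(O)cc(OCc2ccccc2)c2c1O[C@H](c1cc(OCc3ccccc3)c(OCc3ccccc3)c(OCc3ccccc3)c1)[C@H](OCc1ccccc1)C2 | intermediate
22 | (2S,4R)-7,3',4'-trihydroxyflavan-(4→8)-(2R,3R)-epigallocatechin (CNP0211965.1) | Oc1ccc2c(c1)O[C@H](c1ccc(O)c(O)c1)C[C@H]2c1c(O)cc(O)c2c1O[C@H](c1cc(O)c(O)c(O)c1)[C@H](O)C2 | target

Total step count: 14
Longest linear sequence: 11 steps (steps 4 to 14, from 6); the three-step flavanol branch (steps 1 to 3) joins at step 9.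

Steps most likely to fail

1. Step 13 (key step).
- Risk: the conjugate addition may be held back by crowding between the quaternary C4a and the flavan-bearing C8. On acidification, reversal of the addition, alkoxy exchange at the benzyloxy-bearing C5, or dienone–phenol rearrangement could then outrun the dehydration.
- Fallback: close the lower pyran before the union, on a dienone whose C8 is unsubstituted. It sets out from 13 and returns to the route at 21.
- Ester 13 is reduced with i-Bu2AlH at −78 °C to (2R)-2-(benzyloxy)-3-[2-(benzyloxy)-4-hydroxyphenyl]propanal F1.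
- Chelation-controlled addition of 17 (MgBr2·OEt2, CH2Cl2, −78 °C) should give the syn (1R,2R)-2-(benzyloxy)-3-[2-(benzyloxy)-4-hydroxyphenyl]-1-[3,4,5-tris(benzyloxy)phenyl]propan-1-ol F2.
- PhI(OAc)2 in aqueous MeCN converts it into the simple para-quinol 3-(benzyloxy)-4-hydroxy-4-[(2R,3R)-2-(benzyloxy)-3-hydroxy-3-(3,4,5-tris(benzyloxy)phenyl)propyl]cyclohexa-2,5-dienone F3.
- DBU and then camphorsulfonic acid close and aromatise it to 3,5,3',4',5'-penta-O-benzyl-(2R,3R)-epigallocatechin F4, whose 7-hydroxyl is free.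
- Friedel–Crafts alkylation of F4 with 5 (BF3·OEt2, CH2Cl2, −40 °C) at C8, the carbon flanked by the free 7-hydroxyl and O1, then gives 21. Here the phloroglucinol-type nucleophile is clearly more reactive than ring A of the flavanol.

2. Step 9.
- Risk: the flavanyl cation may alkylate ring A of a second flavan molecule instead of 13, may attack the phenol oxygen or the ring carbon between the two oxygens, or may add with incomplete 2,4-trans selectivity.
- Fallback: replace the bimolecular C-alkylation by O-alkylation followed by an oxygen-to-carbon shift. It sets out from 13 and 5 and returns at 14.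
- Mitsunobu etherification (PPh3, diisopropyl azodicarboxylate, toluene, 0 °C) joins the phenol oxygen of 13 to C4 of 5 with inversion. This gives methyl (2R)-2-(benzyloxy)-3-{2-(benzyloxy)-4-[(2S,4R)-7-(benzyloxy)-2-(3,4-bis(benzyloxy)phenyl)chroman-4-yloxy]phenyl}propanoate F5.
- BF3·OEt2 in CH2Cl2 at −78 °C then ionises the benzylic aryl ether. Collapse of the ion pair at the free ortho carbon para to the benzyloxy group (a Lewis-acid-promoted ether-to-ortho-alkylphenol rearrangement) gives 14 in a 1:1 setting, without a free excess of cation.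

3. Step 12.
- Risk: water may be captured at an ortho carbon instead of C4a, the electron-rich benzyloxyarene rings may be oxidised by the trivalent iodine reagent, or the quinol may react further in the acetic acid that is released.
- Fallback: bring in the C4a oxygen with singlet oxygen instead of a phenoxenium ion. It sets out from 18 and returns at 19.
- KHSO5 (as Oxone) with NaHCO3 in MeCN/H2O generates singlet oxygen, which should add to the phenolate of 18 at the para carbon. This gives the para-hydroperoxy dienone F6 (the C4a hydroperoxide corresponding to 19, both epimers).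
- Reduction of the hydroperoxide with Me2S at 0 °C gives 19.

Further compounds
F1 | step 13 | (2R)-2-(benzyloxy)-3-[2-(benzyloxy)-4-hydroxyphenyl]propanal | O=C[C@H](OCc1ccccc1)Cc1ccc(O)cc1OCc1ccccc1
F2 | step 13 | (1R,2R)-2-(benzyloxy)-3-[2-(benzyloxy)-4-hydroxyphenyl]-1-[3,4,5-tris(benzyloxy)phenyl]propan-1-ol | Oc1ccc(C[C@@H](OCc2ccccc2)[C@H](O)c2cc(OCc3ccccc3)c(OCc3ccccc3)c(OCc3ccccc3)c2)c(OCc2ccccc2)c1
F3 | step 13 | 3-(benzyloxy)-4-hydroxy-4-[(2R,3R)-2-(benzyloxy)-3-hydroxy-3-(3,4,5-tris(benzyloxy)phenyl)propyl]cyclohexa-2,5-dienone (both C4 epimers) | O=C1C=CC(O)(C[C@@H](OCc2ccccc2)[C@H](O)c2cc(OCc3ccccc3)c(OCc3ccccc3)c(OCc3ccccc3)c2)C(OCc2ccccc2)=C1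
F4 | step 13 | 3,5,3',4',5'-penta-O-benzyl-(2R,3R)-epigallocatechin (free 7-hydroxyl) | Oc1cc(OCc2ccccc2)c2c(c1)O[C@H](c1cc(OCc3ccccc3)c(OCc3ccccc3)c(OCc3ccccc3)c1)[C@H](OCc1ccccc1)C2
F5 | step 9 | methyl (2R)-2-(benzyloxy)-3-{2-(benzyloxy)-4-[(2S,4R)-7-(benzyloxy)-2-(3,4-bis(benzyloxy)phenyl)chroman-4-yloxy]phenyl}propanoate | COC(=O)[C@H](OCc1ccccc1)Cc1ccc(O[C@@H]2C[C@@H](c3ccc(OCc4ccccc4)c(OCc4ccccc4)c3)Oc3cc(OCc4ccccc4)ccc32)cc1OCc1ccccc1
F6 | step 12 | para-hydroperoxy dienone corresponding to 19 (C4a–OOH, both epimers) | c1ccccc1COc1ccc2c(c1)O[C@H](c1ccc(OCc3ccccc3)c(OCc3ccccc3)c1)C[C@H]2C1=CC(OO)(C[C@@H](OCc2ccccc2)[C@H](O)c2cc(OCc3ccccc3)c(OCc3ccccc3)c(OCc3ccccc3)c2)C(OCc2ccccc2)=CC1=O
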